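**Retrosynthetic overview**

1. Pinane locants: C1/C5 bridgeheads, C2 the spiro carbon, C3/C4 ring CH2, C6 the CMe2 bridge, C7 the CH2 bridge; C4' is the isopropyl-bearing chroman carbon. The dihydropyran ring (O–C2 and C3'–C4') is opened to (1R,5R)-β-pinene 13, syncarpic acid 14 and isobutyraldehyde 15 (three-component Knoevenagel/hetero-Diels–Alder; the trione ring comes intact from 14).
2. 13 ⇐ (1S,5R)-nopinone 12 (Wittig) ⇐ bicyclic β-keto ester 11 (dealkoxycarbonylation).
3. Key disconnection: both carbocycles of 11 are cut at C2–C3 and C1–C7 to the open-chain bromo diester 9, which carries only the C5 stereocenter. Forward, one flask closes the six-membered ring (Dieckmann, C2–C3) and then the cyclobutane (dianion alkylation, C1–C7).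
4. Enabling feature: C2 sits at the carbonyl oxidation level, so it first accepts C3 as an acyl carbon and then acidifies its other neighbour C1 for attack on C7. The gem-dimethyl carbon C6 lies inside the forming C1–C6–C5–C7 ring, and the bicyclo[3.1.1] frame excludes O-alkylation.
5. 9 ⇐ auxiliary-controlled Michael addition to methyl acrylate on the imide from 3,3-dimethylglutaric anhydride 1. Ring order: pinane six-membered ring, cyclobutane, dihydropyran.

Key step: step 6

Assumption: syncarpic acid 14 is treated as a purchasable starting material.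

**Step 1**
Reactants: 1 3,3-dimethylglutaric anhydride (4,4-dimethyloxane-2,6-dione); 2 (S)-4-benzyl-1,3-oxazolidin-2-one
Product: 3 5-[(4S)-4-benzyl-2-oxo-1,3-oxazolidin-3-yl]-3,3-dimethyl-5-oxopentanoic acid
Conditions: 2, n-BuLi, THF, −78 °C; then 1, −78 → 0 °C; aq. HCl
Reagents that add atoms: none
Why: N-acylation of the lithiated oxazolidinone by ring opening of the symmetrical anhydride should give the imide and the free acid in one step, with no regiochemical issue and no new stereocenter.

**Step 2**
Reactants: 3
Product: 4 methyl 5-[(4S)-4-benzyl-2-oxo-1,3-oxazolidin-3-yl]-3,3-dimethyl-5-oxopentanoate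
Conditions: MeI, K2CO3, DMF, 25 °C
Reagents that add atoms: iodomethane, CI
Why: Carboxylate O-alkylation (SN2 esterification) under mild base should leave the imide intact; no stereocenter is formed.

**Step 3**
Reactants: 4; 5 methyl acrylate
Product: 6 dimethyl (4S)-4-[(4S)-4-benzyl-2-oxo-1,3-oxazolidine-3-carbonyl]-3,3-dimethylheptanedioate
Conditions: TiCl3(OiPr), i-Pr2NEt, CH2Cl2, 0 °C; then 5, 0 → 25 °C
Reagents that add atoms: none
Why: Auxiliary-controlled Michael addition of the chelated (Z)-chlorotitanium imide enolate, in which soft enolisation occurs only at the imide α-CH2 and the acrylate approaches the face opposite the benzyl group, should set the (S) centre that becomes pinane C5.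

**Step 4**
Reactants: 6
Product: 8 methyl 3-[(3S)-4,4-dimethyl-6-oxooxan-3-yl]propanoate, via hydroxy diester 7 (not isolated)
Conditions: NaBH4, THF/H2O, 0 → 25 °C; then TsOH (cat.), toluene, 60 °C
Reagents that add atoms: none
Why: Borohydride reduction should cleave the N-acyl oxazolidinone at the exocyclic carbonyl without touching the methyl esters, and acid-catalysed, gem-dimethyl-assisted lactonisation (transesterification) then stores the alcohol as one defined compound (a lactone through the other ester would converge in step 5); the stereocenter is no longer α to a carbonyl and is untouched.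

**Step 5**
Reactants: 8
Product: 9 dimethyl (4S)-4-(bromomethyl)-3,3-dimethylheptanedioate
Conditions: HBr (33 % in AcOH), 70 °C; then MeOH, 60 °C
Reagents that add atoms: hydrogen bromide, Br; methanol, CO
Why: Acid-mediated alkyl–oxygen cleavage of the lactone by bromide (SN2 at the primary carbon) followed by Fischer esterification of the freed acid should give the bromo diester without involving the stereocenter.

**Step 6**
Reactants: 9
Product: 11 methyl (1S,5S)-6,6-dimethyl-2-oxobicyclo[3.1.1]heptane-3-carboxylate, via monocyclic β-keto ester 10 (not isolated)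
Conditions: LiN(iPr)2 (1.1 equiv), THF, −78 → −20 °C; then LiN(iPr)2 (2.3 equiv), DMPU, −78 → 25 °C; aq. NH4Cl
Reagents that add atoms: none
Why: The first charge of base deprotonates the unhindered CH2 next to the side-chain ester (the CH2 beside the quaternary carbon reacts far more slowly), and this enolate attacks the other ester in a Dieckmann condensation (6-exo-trig acyl substitution) that forms C2–C3 and the stabilised enolate of 10. The second charge gives the β-keto ester dianion, whose reactive carbon is the γ-carbon C1, and C1 displaces bromide from C7 (4-exo-tet SN2) to close the cyclobutane. The closest known reaction types are the Dieckmann condensation, γ-alkylation of β-keto ester dianions, and the intramolecular ketone-enolate alkylation of 4-(sulfonyloxymethyl)-3,3-dimethylcyclohexanones that gives nopinone. The new bridgehead centre C1 is fixed by the C5 centre because the one-carbon bridge can only span the ring cis; C5 is never α to a carbonyl, and C3 stays an epimerisable β-keto ester carbon that is removed in step 7. The step needs acylation before any alkylation, C- rather than O-alkylation, and C1 rather than C3 as the nucleophile: ester enolates acylate faster than they close four-membered rings, O-alkylation would need a bridgehead double bond in a 2-oxabicyclo[2.2.2]octene, the dianion reacts at its γ-carbon, and the gem-dimethyl group on C6 inside the forming ring accelerates closure.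

**Step 7**
Reactants: 11
Product: 12 (1S,5R)-6,6-dimethylbicyclo[3.1.1]heptan-2-one (the (1S,5R) enantiomer of nopinone)
Conditions: LiCl, DMSO, H2O, 150 °C
Reagents that add atoms: none
Why: Krapcho dealkoxycarbonylation (chloride attack on the ester methyl, loss of CO2, protonation) should remove the activating ester under neutral conditions that spare the strained ketone, leaving both bridgehead centres untouched.

**Step 8**
Reactants: 12
Product: 13 (1R,5R)-6,6-dimethyl-2-methylidenebicyclo[3.1.1]heptane ((1R,5R)-β-pinene)
Conditions: Ph3PCH3Br, KOtBu, THF, 0 → 65 °C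
Reagents that add atoms: methyltriphenylphosphonium bromide, C[P+](c1ccccc1)(c1ccccc1)c1ccccc1.[Br-]
Why: Wittig methylenation should convert the hindered, enolisable ketone into the exocyclic alkene, and the bridgehead stereocentres cannot epimerise.

**Step 9**
Reactants: 13; 14 syncarpic acid (2,2,4,4-tetramethylcyclohexane-1,3,5-trione); 15 isobutyraldehyde
Product: 17 (1S,2S,4'S,5R)-6,6,6',6',8',8'-hexamethyl-4'-(propan-2-yl)-3',4'-dihydrospiro[bicyclo[3.1.1]heptane-2,2'-chromene]-5',7'(6'H,8'H)-dione (CNP0534730.3), via alkylidene trione 16 (not isolated)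
Conditions: ethylenediammonium diacetate (10 mol %), 14 (1.5 equiv), 15 (2 equiv), toluene, 25 → 80 °C
Reagents that add atoms: none
Why: In this domino Knoevenagel/inverse-electron-demand hetero-Diels–Alder reaction the electron-poor 1-oxadiene 16 should add to the 1,1-disubstituted alkene of 13 with the CH2 terminus bonding to the isopropyl-bearing carbon and oxygen to C2, from the face opposite the gem-dimethyl bridge (spiro centre), and with bridgehead C1 exo and the C3 methylene endo to the oxadiene, which places isopropyl cis to C3 as in 17.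

**Compound list**

1 | 3,3-dimethylglutaric anhydride (4,4-dimethyloxane-2,6-dione) | CC1(C)CC(=O)OC(=O)C1 | starting material
2 | (S)-4-benzyl-1,3-oxazolidin-2-one | O=C1N[C@@H](Cc2ccccc2)CO1 | starting material
3 | 5-[(4S)-4-benzyl-2-oxo-1,3-oxazolidin-3-yl]-3,3-dimethyl-5-oxopentanoic acid | OC(=O)CC(C)(C)CC(=O)N1[C@@H](Cc2ccccc2)COC1=O | intermediate
4 | methyl 5-[(4S)-4-benzyl-2-oxo-1,3-oxazolidin-3-yl]-3,3-dimethyl-5-oxopentanoate | COC(=O)CC(C)(C)CC(=O)N1[C@@H](Cc2ccccc2)COC1=O | intermediate
5 | methyl acrylate | C=CC(=O)OC | starting material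
6 | dimethyl (4S)-4-[(4S)-4-benzyl-2-oxo-1,3-oxazolidine-3-carbonyl]-3,3-dimethylheptanedioate | COC(=O)CC(C)(C)[C@@H](C(=O)N1[C@@H](Cc2ccccc2)COC1=O)CCC(=O)OC | intermediate
7 | dimethyl (4S)-4-(hydroxymethyl)-3,3-dimethylheptanedioate | COC(=O)CC(C)(C)[C@@H](CO)CCC(=O)OC | intermediate
8 | methyl 3-[(3S)-4,4-dimethyl-6-oxooxan-3-yl]propanoate | COC(=O)CC[C@@H]1COC(=O)CC1(C)C | intermediate
9 | dimethyl (4S)-4-(bromomethyl)-3,3-dimethylheptanedioate | COC(=O)CC(C)(C)[C@@H](CBr)CCC(=O)OC | intermediate
10 | methyl (5S)-5-(bromomethyl)-4,4-dimethyl-2-oxocyclohexane-1-carboxylate (formed as its lithium enolate; C1 not defined) | COC(=O)C1C[C@H](CBr)C(C)(C)CC1=O | intermediate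
11 | methyl (1S,5S)-6,6-dimethyl-2-oxobicyclo[3.1.1]heptane-3-carboxylate (C3 epimers and enol) | CC1(C)[C@@H]2CC(C(=O)OC)C(=O)[C@H]1C2 | intermediate
12 | (1S,5R)-6,6-dimethylbicyclo[3.1.1]heptan-2-one | CC1(C)[C@@H]2CCC(=O)[C@H]1C2 | intermediate
13 | (1R,5R)-6,6-dimethyl-2-methylidenebicyclo[3.1.1]heptane ((1R,5R)-β-pinene) | CC1(C)[C@@H]2CCC(=C)[C@H]1C2 | intermediate
14 | syncarpic acid (2,2,4,4-tetramethylcyclohexane-1,3,5-trione) | CC1(C)C(=O)CC(=O)C(C)(C)C1=O | starting material
15 | isobutyraldehyde (2-methylpropanal) | CC(C)C=O | starting material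
16 | 2,2,4,4-tetramethyl-6-(2-methylpropylidene)cyclohexane-1,3,5-trione | CC(C)C=C1C(=O)C(C)(C)C(=O)C(C)(C)C1=O | intermediate
17 | (1S,2S,4'S,5R)-6,6,6',6',8',8'-hexamethyl-4'-(propan-2-yl)-3',4'-dihydrospiro[bicyclo[3.1.1]heptane-2,2'-chromene]-5',7'(6'H,8'H)-dione | CC(C)[C@@H]1C[C@]2(CC[C@@H]3C[C@H]2C3(C)C)OC2=C1C(=O)C(C)(C)C(=O)C2(C)C | target

**Step count and risks**

Total steps: 9. Longest linear sequence: 9 steps (1 → 17); 2, 5, 14 and 15 enter directly.

Most likely to fail, in order:

Step 6. The mono-enolate of 10 may be alkylated at its doubly activated carbon C3 by the bromide before the dianion forms, the base may eliminate HBr, or the strained four-membered closure may be too slow at the dianion stage. The fallback sets out from 9 and returns at 12. The Dieckmann condensation is run alone (KOtBu, THF, 0 °C) and 10 is isolated. Dealkoxycarbonylation (LiCl, wet DMSO, 130 °C) gives (4S)-4-(bromomethyl)-3,3-dimethylcyclohexan-1-one F1. The cyclobutane is then closed through the equilibrating potassium enolate of this simple ketone (KOtBu, t-BuOH/THF, reflux), the enolate alkylation known for the sulfonate analogue, which gives 12 directly and makes step 7 unnecessary. The same two bonds are then formed in consecutive flasks.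

Step 9. Endo/exo discrimination may be weak (C4' epimer), the allylic hydrogens of 13 may be transferred in a competing ene reaction with 16, and a second molecule of 14 may add to 16. The fallback sets out from 14 and 15 and returns at 17. The two are condensed with piperidine (CH2Cl2, 25 °C) to the isolable Mannich base 2,2,4,4-tetramethyl-6-[2-methyl-1-(piperidin-1-yl)propyl]cyclohexane-1,3,5-trione F2. F2 is cleaved to 16 with aqueous HCl/CH2Cl2, and the fresh solution of 16 is added slowly to 13 and a chiral BINOL-derived phosphoric acid (the enantiomer matched to 13) at −20 °C. The face of the oxadiene is then chosen by the hydrogen-bonded catalyst rather than by the substrate bias alone, and the low standing concentration of 16 suppresses the side reactions.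

Step 3. The neopentyl-type titanium enolate may add sluggishly to the acrylate, or facial selectivity may erode. The fallback sets out from 4 and returns at 6. The sodium enolate (NaN(SiMe3)2, THF, −78 °C) is alkylated with allyl iodide, a smaller and more reactive electrophile under the same facial control, to give methyl (4S)-4-[(4S)-4-benzyl-2-oxo-1,3-oxazolidine-3-carbonyl]-3,3-dimethylhept-6-enoate F3. Anti-Markovnikov hydroboration/oxidation (9-BBN, THF; then Me3NO) gives methyl (4S)-4-[(4S)-4-benzyl-2-oxo-1,3-oxazolidine-3-carbonyl]-7-hydroxy-3,3-dimethylheptanoate F4. Oxidation (TEMPO, PhI(OAc)2, MeCN/H2O) gives (4S)-4-[(4S)-4-benzyl-2-oxo-1,3-oxazolidine-3-carbonyl]-7-methoxy-5,5-dimethyl-7-oxoheptanoic acid F5, and esterification (MeI, K2CO3, DMF) gives 6.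

**Further compounds**

F1 | step 6 | (4S)-4-(bromomethyl)-3,3-dimethylcyclohexan-1-one | O=C1CC[C@H](CBr)C(C)(C)C1
F2 | step 9 | 2,2,4,4-tetramethyl-6-[2-methyl-1-(piperidin-1-yl)propyl]cyclohexane-1,3,5-trione | CC(C)C(N1CCCCC1)C1C(=O)C(C)(C)C(=O)C(C)(C)C1=O
F3 | step 3 | methyl (4S)-4-[(4S)-4-benzyl-2-oxo-1,3-oxazolidine-3-carbonyl]-3,3-dimethylhept-6-enoate | COC(=O)CC(C)(C)[C@@H](C(=O)N1[C@@H](Cc2ccccc2)COC1=O)CC=C
F4 | step 3 | methyl (4S)-4-[(4S)-4-benzyl-2-oxo-1,3-oxazolidine-3-carbonyl]-7-hydroxy-3,3-dimethylheptanoate | COC(=O)CC(C)(C)[C@@H](C(=O)N1[C@@H](Cc2ccccc2)COC1=O)CCCO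
F5 | step 3 | (4S)-4-[(4S)-4-benzyl-2-oxo-1,3-oxazolidine-3-carbonyl]-7-methoxy-5,5-dimethyl-7-oxoheptanoic acid | COC(=O)CC(C)(C)[C@@H](C(=O)N1[C@@H](Cc2ccccc2)COC1=O)CCC(=O)O
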